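**Retrosynthetic overview** (atom numbers are those of the tetrahydroindene core of the target: C1 CHMe, C2=C3(Et), C3a, C4 C(Me)CO2H, C5 C(Me)(dienyl), C6=C7(Me), C7a)
1. Target 27 ⇐ methyl ester 26 ⇐ oxirane-fused adduct 25: the C2=C3 alkene of ring A is carried through the ring-forming step as a temporary cis C2–C3 oxirane and revealed afterwards by deoxygenation.
2. Key disconnection: bonds C3a–C7a and C4–C5, by an intramolecular Diels–Alder reaction of the linear epoxy tetraene ester 24 (diene C7a=C7–C6=C5, dienophile C3a=C4–CO2Me); rings A and B close together.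
3. Enabling feature: ring B is a cyclohexene whose C6=C7 double bond lies opposite the C3a–C4 bond that carries the carboxyl group (a Diels–Alder retron), and the three-atom bridge C1–C2–C3 of ring A ties diene terminus C7a to dienophile carbon C3a. The oxirane holds C1 and C3a cis on this bridge without the twist and hydrogen-shift liabilities of a free (Z)-dienoate.
4. 24 ⇐ oxidation/Wittig ⇐ epoxy alcohol 22 ⇐ Stille union (bond C6–C7) of stannane 14 (from the (R)-Roche ester by Corey–Fuchs, Still–Gennari and Sharpless epoxidation) with trienyl iodide 21 (from benzalacetone by Horner–Wadsworth–Emmons, Colvin homologation and carboalumination).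
5. Ring order: oxirane (step 9), rings A and B in one operation (step 18), oxirane removed (step 19).

Key step: step 18

Remark on the chemistry: the target numbering above is used for all intermediates; phosphonate 8, D-(−)-diethyl tartrate and the ylide of step 17 are taken as purchased.

**Route**

Step 1
Reactants: 1 methyl (2R)-3-hydroxy-2-methylpropanoate
Product: 2 methyl (2R)-3-[(tert-butyldimethylsilyl)oxy]-2-methylpropanoate
Conditions: TBSCl, imidazole, CH2Cl2, 0 °C → rt
Reagents that add atoms: tert-butyldimethylsilyl chloride CC(C)(C)[Si](C)(C)Cl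
Why: Silyl ether formation masks the primary alcohol for the organometallic steps and leaves the stereocentre (future C1) untouched.

Step 2
Reactants: 2 methyl (2R)-3-[(tert-butyldimethylsilyl)oxy]-2-methylpropanoate
Product: 3 (2R)-3-[(tert-butyldimethylsilyl)oxy]-2-methylpropanal
Conditions: i-Bu2AlH (1.1 equiv), CH2Cl2, −78 °C; aq. potassium sodium tartrate
Reagents that add atoms: none
Why: Partial ester reduction through the aluminium hemiacetal, which is stable at −78 °C, so the aldehyde is released only on work-up and the α-stereocentre should not epimerise.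

Step 3
Reactants: 3 (2R)-3-[(tert-butyldimethylsilyl)oxy]-2-methylpropanal
Product: 4 tert-butyl{[(2S)-4,4-dibromo-2-methylbut-3-en-1-yl]oxy}dimethylsilane
Conditions: CBr4, PPh3, CH2Cl2, 0 °C
Reagents that add atoms: carbon tetrabromide BrC(Br)(Br)Br
Why: Corey–Fuchs dibromo-olefination (Wittig reaction of Ph3P=CBr2) adds the carbon that becomes C7.

Step 4
Reactants: 4 tert-butyl{[(2S)-4,4-dibromo-2-methylbut-3-en-1-yl]oxy}dimethylsilane
Product: 6 tert-butyldimethyl{[(2S)-2-methylpent-3-yn-1-yl]oxy}silane, via lithium acetylide 5 (not isolated)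
Conditions: n-BuLi (2.1 equiv), THF, −78 → 0 °C; then MeI, −78 °C → rt
Reagents that add atoms: iodomethane CI
Why: Second stage of the Corey–Fuchs sequence (elimination, then bromine–lithium exchange) gives the acetylide, whose C-methylation installs the C7 methyl group.

Step 5
Reactants: 6 tert-butyldimethyl{[(2S)-2-methylpent-3-yn-1-yl]oxy}silane
Product: 7 (2S)-2-methylpent-3-yn-1-ol
Conditions: CSA (cat.), MeOH, rt
Reagents that add atoms: none
Why: Acid-catalysed methanolysis of a primary silyl ether is mild enough for the propargylic stereocentre.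

Step 6
Reactants: 8 methyl 2-[bis(2,2,2-trifluoroethoxy)phosphoryl]acetate
Product: 9 methyl 2-[bis(2,2,2-trifluoroethoxy)phosphoryl]butanoate (racemic)
Conditions: NaH, EtI, DMF, 0 °C → rt
Reagents that add atoms: iodoethane CCI
Why: C-Alkylation of the stabilised phosphonoacetate anion provides the α-ethyl Still–Gennari reagent that delivers C3, its ethyl group and C3a.

Step 7
Reactants: 7 (2S)-2-methylpent-3-yn-1-ol; 9 methyl 2-[bis(2,2,2-trifluoroethoxy)phosphoryl]butanoate
Product: 11 methyl (2Z,4R)-2-ethyl-4-methylhept-2-en-5-ynoate, via (2S)-2-methylpent-3-ynal 10 (not isolated)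
Conditions: Dess–Martin periodinane, NaHCO3, CH2Cl2, 0 °C, cold filtration; then added to 9, KN(SiMe3)2, 18-crown-6, THF, −78 °C
Reagents that add atoms: none
Why: Dess–Martin oxidation followed at once by Still–Gennari olefination, in which the electron-poor trifluoroethyl phosphonate under dissociating conditions should give the (Z)-trisubstituted enoate under kinetic control, while low temperature and the non-isolated aldehyde limit racemisation at C1.

Step 8
Reactants: 11 methyl (2Z,4R)-2-ethyl-4-methylhept-2-en-5-ynoate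
Product: 12 (2Z,4R)-2-ethyl-4-methylhept-2-en-5-yn-1-ol
Conditions: i-Bu2AlH (2.2 equiv), CH2Cl2, −78 °C
Reagents that add atoms: none
Why: 1,2-Reduction of the enoate to the allylic alcohol leaves the alkyne and the alkene geometry intact.

Step 9
Reactants: 12 (2Z,4R)-2-ethyl-4-methylhept-2-en-5-yn-1-ol
Product: 13 {(2R,3S)-2-ethyl-3-[(2S)-pent-3-yn-2-yl]oxiran-2-yl}methanol
Conditions: Ti(OiPr)4, D-(−)-diethyl tartrate, t-BuOOH, 4 Å molecular sieves, CH2Cl2, −20 °C
Reagents that add atoms: tert-butyl hydroperoxide CC(C)(C)OO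
Why: Sharpless asymmetric epoxidation in which the D-(−)-tartrate should deliver oxygen to the alkene face that, with C1–H eclipsing the alkene (allylic 1,3-strain against the cis CH2OH), carries the slim propynyl group and not the C1 methyl, so reagent and substrate preferences coincide and set C2 and C3 of the temporary oxirane.

Step 10
Reactants: 13 {(2R,3S)-2-ethyl-3-[(2S)-pent-3-yn-2-yl]oxiran-2-yl}methanol
Product: 14 {(2R,3S)-2-ethyl-3-[(2S,3E)-4-(tributylstannyl)pent-3-en-2-yl]oxiran-2-yl}methanol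
Conditions: Bu3SnH, PdCl2(PPh3)2 (cat.), THF, 0 °C → rt
Reagents that add atoms: tributyltin hydride CCCC[SnH](CCCC)CCCC
Why: Palladium-catalysed syn-hydrostannation should place tin on the alkyne carbon remote from the branched C1 (future C7) and hydrogen on C7a, giving the (E)-alkenylstannane.

Step 11
Reactants: 15 (3E)-4-phenylbut-3-en-2-one
Product: 16 ethyl (2E,4E)-3-methyl-5-phenylpenta-2,4-dienoate
Conditions: (EtO)2P(O)CH2CO2Et, NaH, THF, 0 °C → reflux
Reagents that add atoms: triethyl phosphonoacetate CCOC(=O)CP(=O)(OCC)OCC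
Why: Horner–Wadsworth–Emmons olefination of the methyl ketone should favour the isomer with the ester trans to the larger styryl group, and the minor (2Z)-isomer is removed by chromatography.

Step 12
Reactants: 16 ethyl (2E,4E)-3-methyl-5-phenylpenta-2,4-dienoate
Product: 17 (2E,4E)-3-methyl-5-phenylpenta-2,4-dien-1-ol
Conditions: i-Bu2AlH, CH2Cl2, −78 °C
Reagents that add atoms: none
Why: 1,2-Reduction of the dienoate to the allylic alcohol without touching the diene.

Step 13
Reactants: 17 (2E,4E)-3-methyl-5-phenylpenta-2,4-dien-1-ol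
Product: 18 (2E,4E)-3-methyl-5-phenylpenta-2,4-dienal
Conditions: MnO2, CH2Cl2, rt
Reagents that add atoms: none
Why: Selective oxidation of the allylic alcohol on MnO2 should preserve both alkene geometries.

Step 14
Reactants: 18 (2E,4E)-3-methyl-5-phenylpenta-2,4-dienal
Product: 19 [(1E,3E)-3-methylhexa-1,3-dien-5-yn-1-yl]benzene
Conditions: Me3SiCHN2, n-BuLi, THF, −78 °C → rt
Reagents that add atoms: trimethylsilyldiazomethane C[Si](C)(C)C=[N+]=[N-]
Why: Colvin rearrangement (1,2-addition of the lithiated diazo reagent, Peterson-type loss of silanolate, 1,2-hydrogen shift of the alkylidene carbene) gives the terminal alkyne, whose new carbon becomes C6.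

Step 15
Reactants: 19 [(1E,3E)-3-methylhexa-1,3-dien-5-yn-1-yl]benzene
Product: 21 [(1E,3E,5E)-6-iodo-3,5-dimethylhexa-1,3,5-trien-1-yl]benzene, via alkenylalane 20 (not isolated)
Conditions: Me3Al, Cp2ZrCl2 (cat.), CH2Cl2, rt; then I2, THF, −30 °C
Reagents that add atoms: trimethylaluminium C[Al](C)C; iodine II
Why: Zirconium-catalysed syn-carboalumination puts the methyl group on the internal carbon (future C5) and aluminium on the terminus (future C6), and iodinolysis with retention gives the (E)-iodide.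

Step 16
Reactants: 14 {(2R,3S)-2-ethyl-3-[(2S,3E)-4-(tributylstannyl)pent-3-en-2-yl]oxiran-2-yl}methanol; 21 [(1E,3E,5E)-6-iodo-3,5-dimethylhexa-1,3,5-trien-1-yl]benzene
Product: 22 {(2R,3S)-2-ethyl-3-[(2S,3E,5E,7E,9E)-4,6,8-trimethyl-10-phenyldeca-3,5,7,9-tetraen-2-yl]oxiran-2-yl}methanol
Conditions: Pd2(dba)3 (cat.), AsPh3, CuI (cat.), NMP, rt → 40 °C, dark
Reagents that add atoms: none
Why: Stille cross-coupling forms the C6–C7 bond with retention at both alkenyl partners, and the non-allylic oxirane and free alcohol should be inert to zerovalent palladium.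

Step 17
Reactants: 22 {(2R,3S)-2-ethyl-3-[(2S,3E,5E,7E,9E)-4,6,8-trimethyl-10-phenyldeca-3,5,7,9-tetraen-2-yl]oxiran-2-yl}methanol
Product: 24 methyl (2E)-3-{(2R,3S)-2-ethyl-3-[(2S,3E,5E,7E,9E)-4,6,8-trimethyl-10-phenyldeca-3,5,7,9-tetraen-2-yl]oxiran-2-yl}-2-methylprop-2-enoate, via epoxy aldehyde 23 (not isolated)
Conditions: Dess–Martin periodinane, NaHCO3, CH2Cl2, 0 °C; then Ph3P=C(Me)CO2Me, rt
Reagents that add atoms: methyl 2-(triphenylphosphoranylidene)propanoate COC(=O)C(C)=P(c1ccccc1)(c1ccccc1)c1ccccc1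
Why: Dess–Martin oxidation gives an aldehyde without α-hydrogen, and Wittig olefination with the stabilised ylide should give the (E)-2-methyl enoate; the dienophile is installed last because a vinyl oxirane would not survive the palladium step.

Step 18
Reactants: 24 methyl (2E)-3-{(2R,3S)-2-ethyl-3-[(2S,3E,5E,7E,9E)-4,6,8-trimethyl-10-phenyldeca-3,5,7,9-tetraen-2-yl]oxiran-2-yl}-2-methylprop-2-enoate
Product: 25 methyl (1S,2S,3R,3aS,4R,5S,7aS)-2,3-epoxy-3-ethyl-1,4,5,7-tetramethyl-5-[(1E,3E)-2-methyl-4-phenylbuta-1,3-dien-1-yl]-2,3,3a,4,5,7a-hexahydro-1H-indene-4-carboxylate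
Conditions: toluene (0.005 M), BHT (cat.), 110 °C, dark
Reagents that add atoms: none
Why: Thermal intramolecular Diels–Alder reaction, a concerted but asynchronous [4+2] in which the C3a–C7a bond leads because C3a is the β-carbon of the enoate and C5 best carries positive charge; the closest precedent is the cyclisation of ester-activated (E,E)-1,3,8-nonatrienes to trans-hydrindenes, including closures that build vicinal quaternary carbons. Ring A (five-membered) closes by bond C3a–C7a between the tethered diene terminus and the tethered dienophile carbon across the three-atom bridge C1–C2–C3, and ring B (six-membered) closes by the cycloaddition itself through bond C4–C5. C3a and C7a: the trans ring fusion should follow from the transition state with the bridge exo and the ester endo, because in the cis-fused alternative C3 with its ethyl group would lie under the C7 methyl. C4 and C5: with the ester endo, suprafacial addition copies the (E)-geometry of the C3a=C4 enoate and of the C5=C6 alkene into the cis relation of CO2Me and the dienyl group and of the two methyl groups. Facial choice relative to C1 comes from allylic 1,3-strain, since C1–H eclipses the C7a=C7 bond beside the C7 methyl and the bridge therefore attacks anti to the C1 methyl, which ends cis to H7a, and the cis-oxirane adds a matched bias by placing its oxygen rather than the ethyl group beside the C4 methyl. The step needs site selectivity (only the proximal diene gives a five-membered ring A), endo/exo selectivity and facial selectivity, secured by the tether length, the C7 methyl, and C1 together with the oxirane.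

Step 19
Reactants: 25 methyl (1S,2S,3R,3aS,4R,5S,7aS)-2,3-epoxy-3-ethyl-1,4,5,7-tetramethyl-5-[(1E,3E)-2-methyl-4-phenylbuta-1,3-dien-1-yl]-2,3,3a,4,5,7a-hexahydro-1H-indene-4-carboxylate
Product: 26 methyl (1R,3aR,4R,5S,7aS)-3-ethyl-1,4,5,7-tetramethyl-5-[(1E,3E)-2-methyl-4-phenylbuta-1,3-dien-1-yl]-3a,4,5,7a-tetrahydro-1H-indene-4-carboxylate
Conditions: WCl6, n-BuLi (2 equiv per W), THF, −78 °C → rt; then 25, rt → 50 °C
Reagents that add atoms: none
Why: Tungsten-mediated epoxide deoxygenation (oxygen-atom transfer to lower-valent tungsten chloride) is known to tolerate esters and olefins on trisubstituted oxiranes and here unveils the C2=C3 alkene, whose geometry is fixed by the ring.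

Step 20
Reactants: 26 methyl (1R,3aR,4R,5S,7aS)-3-ethyl-1,4,5,7-tetramethyl-5-[(1E,3E)-2-methyl-4-phenylbuta-1,3-dien-1-yl]-3a,4,5,7a-tetrahydro-1H-indene-4-carboxylate
Product: 27 zyggomphic acid B, (1R,3aR,4R,5S,7aS)-3-ethyl-1,4,5,7-tetramethyl-5-[(1E,3E)-2-methyl-4-phenylbuta-1,3-dien-1-yl]-3a,4,5,7a-tetrahydro-1H-indene-4-carboxylic acid
Conditions: NaSEt, DMF, 80 °C; then aq. HCl to pH 3
Reagents that add atoms: none
Why: SN2 demethylation by thiolate at the ester methyl group is chosen because the carbonyl, flanked by two quaternary carbons, is shielded from saponification, and no stereocentre is touched.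

**Compound list**
1 | methyl (2R)-3-hydroxy-2-methylpropanoate | C[C@H](CO)C(=O)OC | starting material
2 | methyl (2R)-3-[(tert-butyldimethylsilyl)oxy]-2-methylpropanoate | C[C@H](CO[Si](C)(C)C(C)(C)C)C(=O)OC | intermediate
3 | (2R)-3-[(tert-butyldimethylsilyl)oxy]-2-methylpropanal | C[C@H](CO[Si](C)(C)C(C)(C)C)C=O | intermediate
4 | tert-butyl{[(2S)-4,4-dibromo-2-methylbut-3-en-1-yl]oxy}dimethylsilane | C[C@H](CO[Si](C)(C)C(C)(C)C)C=C(Br)Br | intermediate
5 | lithium acetylide, tert-butyl{[(2S)-4-lithio-2-methylbut-3-yn-1-yl]oxy}dimethylsilane | C[C@H](CO[Si](C)(C)C(C)(C)C)C#C[Li] | intermediate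
6 | tert-butyldimethyl{[(2S)-2-methylpent-3-yn-1-yl]oxy}silane | C[C@H](CO[Si](C)(C)C(C)(C)C)C#CC | intermediate
7 | (2S)-2-methylpent-3-yn-1-ol | C[C@H](CO)C#CC | intermediate
8 | methyl 2-[bis(2,2,2-trifluoroethoxy)phosphoryl]acetate | COC(=O)CP(=O)(OCC(F)(F)F)OCC(F)(F)F | starting material
9 | methyl 2-[bis(2,2,2-trifluoroethoxy)phosphoryl]butanoate (racemic) | CCC(C(=O)OC)P(=O)(OCC(F)(F)F)OCC(F)(F)F | intermediate
10 | (2S)-2-methylpent-3-ynal | C[C@H](C=O)C#CC | intermediate
11 | methyl (2Z,4R)-2-ethyl-4-methylhept-2-en-5-ynoate | COC(=O)/C(CC)=C\[C@@H](C)C#CC | intermediate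
12 | (2Z,4R)-2-ethyl-4-methylhept-2-en-5-yn-1-ol | OC/C(CC)=C\[C@@H](C)C#CC | intermediate
13 | {(2R,3S)-2-ethyl-3-[(2S)-pent-3-yn-2-yl]oxiran-2-yl}methanol | OC[C@@]1(CC)O[C@H]1[C@@H](C)C#CC | intermediate
14 | {(2R,3S)-2-ethyl-3-[(2S,3E)-4-(tributylstannyl)pent-3-en-2-yl]oxiran-2-yl}methanol | OC[C@@]1(CC)O[C@H]1[C@@H](C)/C=C(C)/[Sn](CCCC)(CCCC)CCCC | intermediate
15 | (3E)-4-phenylbut-3-en-2-one | CC(=O)/C=C/c1ccccc1 | starting material
16 | ethyl (2E,4E)-3-methyl-5-phenylpenta-2,4-dienoate | CCOC(=O)/C=C(C)/C=C/c1ccccc1 | intermediate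
17 | (2E,4E)-3-methyl-5-phenylpenta-2,4-dien-1-ol | OC/C=C(C)/C=C/c1ccccc1 | intermediate
18 | (2E,4E)-3-methyl-5-phenylpenta-2,4-dienal | O=C/C=C(C)/C=C/c1ccccc1 | intermediate
19 | [(1E,3E)-3-methylhexa-1,3-dien-5-yn-1-yl]benzene | C#C/C=C(C)/C=C/c1ccccc1 | intermediate
20 | dimethyl[(1E,3E,5E)-2,4-dimethyl-6-phenylhexa-1,3,5-trien-1-yl]alane | C[Al](C)/C=C(C)/C=C(C)/C=C/c1ccccc1 | intermediate
21 | [(1E,3E,5E)-6-iodo-3,5-dimethylhexa-1,3,5-trien-1-yl]benzene | I/C=C(C)/C=C(C)/C=C/c1ccccc1 | intermediate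
22 | {(2R,3S)-2-ethyl-3-[(2S,3E,5E,7E,9E)-4,6,8-trimethyl-10-phenyldeca-3,5,7,9-tetraen-2-yl]oxiran-2-yl}methanol | OC[C@@]1(CC)O[C@H]1[C@@H](C)/C=C(C)/C=C(C)/C=C(C)/C=C/c1ccccc1 | intermediate
23 | (2S,3S)-2-ethyl-3-[(2S,3E,5E,7E,9E)-4,6,8-trimethyl-10-phenyldeca-3,5,7,9-tetraen-2-yl]oxirane-2-carbaldehyde | O=C[C@@]1(CC)O[C@H]1[C@@H](C)/C=C(C)/C=C(C)/C=C(C)/C=C/c1ccccc1 | intermediate
24 | methyl (2E)-3-{(2R,3S)-2-ethyl-3-[(2S,3E,5E,7E,9E)-4,6,8-trimethyl-10-phenyldeca-3,5,7,9-tetraen-2-yl]oxiran-2-yl}-2-methylprop-2-enoate | COC(=O)/C(C)=C/[C@@]1(CC)O[C@H]1[C@@H](C)/C=C(C)/C=C(C)/C=C(C)/C=C/c1ccccc1 | intermediate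
25 | methyl (1S,2S,3R,3aS,4R,5S,7aS)-2,3-epoxy-3-ethyl-1,4,5,7-tetramethyl-5-[(1E,3E)-2-methyl-4-phenylbuta-1,3-dien-1-yl]-2,3,3a,4,5,7a-hexahydro-1H-indene-4-carboxylate | CC[C@@]15O[C@H]5[C@@H](C)[C@@H]2C(C)=C[C@](C)(/C=C(C)/C=C/c3ccccc3)[C@](C)(C(=O)OC)[C@@H]12 | intermediate
26 | methyl (1R,3aR,4R,5S,7aS)-3-ethyl-1,4,5,7-tetramethyl-5-[(1E,3E)-2-methyl-4-phenylbuta-1,3-dien-1-yl]-3a,4,5,7a-tetrahydro-1H-indene-4-carboxylate | CCC1=C[C@@H](C)[C@@H]2C(C)=C[C@](C)(/C=C(C)/C=C/c3ccccc3)[C@](C)(C(=O)OC)[C@@H]12 | intermediate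
27 | zyggomphic acid B | CCC1=C[C@@H](C)[C@@H]2C(C)=C[C@](C)(/C=C(C)/C=C/c3ccccc3)[C@](C)(C(=O)O)[C@@H]12 | target

**Step count and risks**

Total step count: 20. Longest linear sequence: 14 steps (steps 1–5, 7–10, 16–20, from the Roche ester 1).

Steps most likely to fail:

Step 18. The cycloaddition joins two fully substituted carbons and may be slow enough for thermal decay of the vinyl oxirane and polyene to compete, or endo/exo control may erode towards the cis-fused hydrindene. The fallback sets out from 22 and changes the dienophile. Oxidation as in step 17 gives aldehyde 23, and Wittig reaction with Ph3P=C(Me)CHO (CH2Cl2, rt) would give the epoxy tetraene enal F1. As a more electrophilic and more endo-selective dienophile it should cyclise at or slightly above room temperature to the adduct aldehyde F2. Pinnick oxidation (NaClO2, NaH2PO4, 2-methylbut-2-ene, t-BuOH/H2O) would give the epoxy acid F3, and methylation with Me3SiCHN2 (MeOH/toluene) returns to the route at 25.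

Step 19. The oxirane oxygen sits between the C1 methyl and the C4 quaternary carbon, so oxygen transfer to tungsten may be slow and acid-induced opening at the tertiary C3 (hydride shift or chloride capture) may take over. The fallback sets out from 25 and replaces direct deoxygenation by a two-step anti opening and anti elimination. PhSeNa (from PhSeSePh and NaBH4, EtOH, reflux) should open the oxirane at the secondary C2 with inversion to give the trans hydroxy selenide F4. SOCl2 and Et3N (CH2Cl2, 0 °C) would then expel the hydroxyl and phenylselanyl groups through an episelenonium ion, returning to the route at 26.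

Step 10. Regiocontrol in the tin hydride addition to the dialkyl alkyne may erode, reductive dimerisation of the hydride may outrun the slow addition, and transfer from the α-methyl stannane in step 16 may be sluggish. The fallback sets out from 13 and reverses the polarity of the coupling. Silylation (TBSCl, imidazole) gives the silyl ether F5. Hydrozirconation with Cp2Zr(H)Cl (THF, 50 °C, zirconium settling on the methyl-bearing carbon) and iodinolysis give the alkenyl iodide F6. Negishi coupling with alkenylalane 20 (made as in step 15, freed of excess Me3Al and used without iodinolysis; ZnCl2, Pd(PPh3)4, THF) gives the tetraene silyl ether F7, and Bu4NF (THF) returns to the route at 22.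

Further compounds
F1 | step 18 | (2E)-3-{(2R,3S)-2-ethyl-3-[(2S,3E,5E,7E,9E)-4,6,8-trimethyl-10-phenyldeca-3,5,7,9-tetraen-2-yl]oxiran-2-yl}-2-methylprop-2-enal | O=C/C(C)=C/[C@@]1(CC)O[C@H]1[C@@H](C)/C=C(C)/C=C(C)/C=C(C)/C=C/c1ccccc1
F2 | step 18 | (1S,2S,3R,3aS,4R,5S,7aS)-2,3-epoxy-3-ethyl-1,4,5,7-tetramethyl-5-[(1E,3E)-2-methyl-4-phenylbuta-1,3-dien-1-yl]-2,3,3a,4,5,7a-hexahydro-1H-indene-4-carbaldehyde | CC[C@@]15O[C@H]5[C@@H](C)[C@@H]2C(C)=C[C@](C)(/C=C(C)/C=C/c3ccccc3)[C@](C)(C=O)[C@@H]12
F3 | step 18 | (1S,2S,3R,3aS,4R,5S,7aS)-2,3-epoxy-3-ethyl-1,4,5,7-tetramethyl-5-[(1E,3E)-2-methyl-4-phenylbuta-1,3-dien-1-yl]-2,3,3a,4,5,7a-hexahydro-1H-indene-4-carboxylic acid | CC[C@@]15O[C@H]5[C@@H](C)[C@@H]2C(C)=C[C@](C)(/C=C(C)/C=C/c3ccccc3)[C@](C)(C(=O)O)[C@@H]12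
F4 | step 19 | methyl 3-ethyl-3-hydroxy-1,4,5,7-tetramethyl-5-[(1E,3E)-2-methyl-4-phenylbuta-1,3-dien-1-yl]-2-(phenylselanyl)-2,3,3a,4,5,7a-hexahydro-1H-indene-4-carboxylate (hydroxyl and selanyl trans) | CC[C@]1(O)[C@H]([Se]c4ccccc4)[C@@H](C)[C@@H]2C(C)=C[C@](C)(/C=C(C)/C=C/c3ccccc3)[C@](C)(C(=O)OC)[C@@H]12
F5 | step 10 | tert-butyl({(2R,3S)-2-ethyl-3-[(2S)-pent-3-yn-2-yl]oxiran-2-yl}methoxy)dimethylsilane | CC(C)(C)[Si](C)(C)OC[C@@]1(CC)O[C@H]1[C@@H](C)C#CC
F6 | step 10 | tert-butyl({(2R,3S)-2-ethyl-3-[(2S,3E)-4-iodopent-3-en-2-yl]oxiran-2-yl}methoxy)dimethylsilane | CC(C)(C)[Si](C)(C)OC[C@@]1(CC)O[C@H]1[C@@H](C)/C=C(C)/I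
F7 | step 10 | tert-butyl({(2R,3S)-2-ethyl-3-[(2S,3E,5E,7E,9E)-4,6,8-trimethyl-10-phenyldeca-3,5,7,9-tetraen-2-yl]oxiran-2-yl}methoxy)dimethylsilane | CC(C)(C)[Si](C)(C)OC[C@@]1(CC)O[C@H]1[C@@H](C)/C=C(C)/C=C(C)/C=C(C)/C=C/c1ccccc1
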